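**The question.** I had to say what the flask charged with 0.72 M of Q holds at 25 h.

| flask | Q | L | remark | time |
|---|---|---|---|---|
| south-west | 0.36 M | 190 mM (held) | run made earlier |  |
| north | 0.54 M | 190 mM (held) | run made earlier |  |
| flask | 0.72 M | 190 mM (held) |  | 25 h |

- south-west (time / h: Z / %, Q / %): 4.00: 79.0, 21.0; 8.00: 78.9, 21.6; 12.0: 78.9, 20.7; 15.0: 78.8, 19.8
- north (time / h: Z / %, Q / %): 4.00: 72.8, 26.8; 8.00: 73.6, 26.5; 12.0: 73.8, 27.1; 15.0: 72.7, 26.9

(readings scatter by 0.5 percentage points)

* concentration of Z at 25 h, in M
* concentration of Q at 25 h, in M
* concentration of E at 25 h, in M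

- at the start none of E is dissolved
- steps under discussion: L <-> E; Q + E <-> Z + X

**Two amounts.** The south-west run showed Z at 79.0% after 4.00 h, far earlier than the asked time, and 78.8% after 15.0 h, a drift within the scatter of 0.5 percentage points, so I read both runs as at rest, under thermodynamic control, and set time aside. I assumed that L keeps dissolved E steady and that each Z comes with one X, so Z squared over the Q left should stay constant across charges. Averaged over each run's readings, this quotient was 1.08 M in the south-west run and 1.08 M in the north run, and I carried their mean, 1.08 M.

**The zero.** Twice that quotient, 2.16 M, is the half-way charge, the charge at which, at rest under this held L, Z and Q stand equal, each half of it, and it is a value read from the runs, with their scatter. The flask's charge is 0.333 of this, less than the half-way charge, so I expected Z to lead, and the quotient gave me 0.494 M of Z and 0.226 M of Q.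

**The forecast.** It gave 0.494 M of Z, 0.226 M of Q and 0.1 M of E, adding “E itself is not identifiable”.

**The result.** The flask gave 0.494 M of Z, 0.226 M of Q and 0.190 M of E, more E than forecast.

    L ⇌ E, rate k1*(csat - [E]) (kL = 3.25 /h)
    Q + E ⇌ Z + X (K = 5.70, k = 43.6 /M/h)

**At rest.** Below the half-way charge of 2.16 M, the flask ended with 68.7% as Z. The neighbour charged with 2.9 M, above it, reckons by the quotient to 1.31 M of Z; it held 1.31 M, with Z at 45.2% and Q at 54.8%. The flask had Z at 67.8% after 2.50 h and 68.7% after 12.5 h. Left ten times as long, the flask still held 0.494 M of Z.

(The runs stem from a simulated flask for substances that don't exist.)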